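**Strategy**

- Retrosynthesis: the C3–Br bond is cut first (electrophilic bromination). The C2–Br bond is cut next, which reveals C2 as a lactam carbonyl (7-bromooxindole). Then the N1–C2 amide bond is cut, and last the C3–C3a bond, giving 2-bromoaniline (1) and ethyl (methylthio)acetate (2).
- Forward: the benzene ring is bought with the C7 bromine in place. C3–C3a is made by a [2,3]-sigmatropic shift of an anilino azasulfonium ylide, the five-membered ring closes as a lactam, and sulfur is removed. The pyrrole ring becomes aromatic only when POBr3 installs Br at C2, and NBS then brominates C3.
- Enabling feature: Br at C2 sits next to N1, so C2 is a lactam carbonyl in disguise. Br at C7 occupies one of the two ring carbons ortho to nitrogen, so only one ortho C–H (the future C3a) can accept the shift.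
- Stereochemistry: the target is achiral. The only stereocentre on the way (C3 of the sulfide intermediates) is racemic and is erased on desulfurisation.

Key step: step 1

Remark: tert-butyl hypochlorite (3) is taken as a purchased reagent; it can equally be made fresh from tert-butanol, NaOCl and acetic acid.

**Route**

Step 1
Reactants: 1 2-bromoaniline; 2 ethyl (methylthio)acetate; 3 tert-butyl hypochlorite
Product: 8 ethyl 2-(2-amino-3-bromophenyl)-2-(methylthio)acetate (racemic), via N-chloro-2-bromoaniline 4 (not isolated), via azasulfonium chloride 5 (not isolated), via azasulfonium ylide 6 (not isolated), via cyclohexadienimine 7 (not isolated)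
Conditions: 3 (1.0 equiv), CH2Cl2, −65 °C; then 2, −65 °C, 1 h; then Et3N, −65 °C to rt
Reagents that add atoms: none
Why: N-Chlorination of 1 by 3 and attack of the sulfide sulfur of 2 on the N–Cl nitrogen give the azasulfonium chloride 5, and Et3N removes the acidic proton between sulfur and the ester to give the stabilised ylide 6. The ylide 6 should undergo a concerted [2,3]-sigmatropic shift of the Sommelet–Hauser type (the Gassman oxindole synthesis) through a five-membered transition state, in which the ylide carbon bonds to the ortho ring carbon while the S–N bond breaks, and the dienimine 7 tautomerises to the aromatic amino ester 8. No ring closes here: the new bond is the future C3–C3a bond, and the lactam ring is closed separately in step 2. The carbon bearing SMe becomes a stereocentre with no controlling element, so it forms racemic and is deleted in step 3. The selectivity needed is ortho regioselectivity, and the substrate secures it, because a shift onto the bromine-bearing ortho carbon gives a dienimine that cannot rearomatise by proton loss, so only the single ortho C–H carbon leads to product. The weakly basic haloaniline gives an N-chloro derivative that should persist at −65 °C, and the free NH2 needs no protection.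

Step 2
Reactants: 8 ethyl 2-(2-amino-3-bromophenyl)-2-(methylthio)acetate
Product: 9 7-bromo-3-(methylthio)indolin-2-one (racemic)
Conditions: 2 M aq HCl, Et2O, rt
Reagents that add atoms: none
Why: Acid-catalysed intramolecular aminolysis of the ethyl ester by the ortho amino group (5-exo-trig lactamisation forming N1–C2, the second half of the Gassman oxindole synthesis) should be fast for a five-membered anilide even with the bromine-flanked nitrogen, and the stereocentre stays racemic.

Step 3
Reactants: 9 7-bromo-3-(methylthio)indolin-2-one
Product: 10 7-bromoindolin-2-one (7-bromooxindole)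
Conditions: Zn dust, AcOH, rt to 50 °C
Reagents that add atoms: none
Why: This is a dissolving-metal reduction of an α-sulfenyl carbonyl compound, in which electron transfer from zinc to the benzylic, lactam-activated C3–S bond expels methanethiolate and acetic acid protonates the zinc enolate, while the aryl C–Br bond is inert to Zn/AcOH (a Ni hydrogenolysis catalyst is avoided for that reason).

Step 4
Reactants: 10 7-bromoindolin-2-one; 11 phosphorus oxybromide
Product: 12 2,7-dibromo-1H-indole
Conditions: POBr3 (11), imidazole, ClCH2CH2Cl, 80 °C; cold aq NaHCO3 quench; used at once, kept from light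
Reagents that add atoms: phosphorus oxybromide 11, O=P(Br)(Br)Br
Why: This is a dehydrative bromination of a lactam (the bromo counterpart of the POCl3 conversion of oxindoles into 2-chloroindoles), in which the 2-hydroxyindole tautomer is O-phosphorylated, bromide adds at C2 and the dibromophosphate leaves with gain of pyrrole aromaticity, while imidazole buffers the HBr that would otherwise degrade the acid-sensitive 2-bromoindole.

Step 5
Reactants: 12 2,7-dibromo-1H-indole; 13 N-bromosuccinimide
Product: 14 2,3,7-tribromo-1H-indole (target)
Conditions: NBS (13, 1.0 equiv), THF, −78 to 0 °C, dark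
Reagents that add atoms: N-bromosuccinimide 13, O=C1CCC(=O)N1Br
Why: Electrophilic aromatic substitution at C3, the most nucleophilic carbon of the indole and the only free pyrrole position, is much faster than attack on the bromine-deactivated benzene ring, so one equivalent of NBS at low temperature should stop at the tribromide.

**Compound list**

1 | 2-bromoaniline | Nc1ccccc1Br | starting material
2 | ethyl (methylthio)acetate | CCOC(=O)CSC | starting material
3 | tert-butyl hypochlorite | CC(C)(C)OCl | starting material
4 | N-chloro-2-bromoaniline | ClNc1ccccc1Br | intermediate
5 | (2-bromoanilino)(2-ethoxy-2-oxoethyl)methylsulfonium chloride (racemic at sulfur) | CCOC(=O)C[S+](C)Nc1ccccc1Br.[Cl-] | intermediate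
6 | (2-bromoanilino)(methyl)sulfonium (ethoxycarbonyl)methylide (racemic at sulfur) | CCOC(=O)[CH-][S+](C)Nc1ccccc1Br | intermediate
7 | ethyl 2-(5-bromo-6-iminocyclohexa-2,4-dien-1-yl)-2-(methylthio)acetate (mixture of stereoisomers) | CCOC(=O)C(SC)C1C=CC=C(Br)C1=N | intermediate
8 | ethyl 2-(2-amino-3-bromophenyl)-2-(methylthio)acetate (racemic) | CCOC(=O)C(SC)c1cccc(Br)c1N | intermediate
9 | 7-bromo-3-(methylthio)indolin-2-one (racemic) | CSC1C(=O)Nc2c(Br)cccc21 | intermediate
10 | 7-bromoindolin-2-one (7-bromooxindole) | O=C1Cc2cccc(Br)c2N1 | intermediate
11 | phosphorus oxybromide | O=P(Br)(Br)Br | starting material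
12 | 2,7-dibromo-1H-indole | Brc1cc2cccc(Br)c2[nH]1 | intermediate
13 | N-bromosuccinimide | O=C1CCC(=O)N1Br | starting material
14 | 2,3,7-tribromo-1H-indole | Brc1[nH]c2c(Br)cccc2c1Br | target

**Count**

Total steps: 5. Longest linear sequence: 5 steps (1 to 14).

**Steps most likely to fail, with fallbacks**

Step 1. The N-chloroaniline may chlorinate its own ring, or S–N bond formation at the hindered, weakly nucleophilic nitrogen may be too slow, so that little azasulfonium salt reaches the ylide stage. The fallback reverses the polarity of the S–N bond formation and sets out from 2. SO2Cl2 in CH2Cl2 at −78 °C should convert the sulfide into chloro(2-ethoxy-2-oxoethyl)methylsulfonium chloride F1. Aniline 1 is then added with 1,8-bis(dimethylamino)naphthalene as acid scavenger, so that the nitrogen attacks the electrophilic sulfur. This gives the azasulfonium chloride 5, where the route is rejoined (Et3N, then as in step 1), and the N-chloroaniline 4 is no longer needed.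

Step 3. The C–S cleavage may stall at the lactam oxidation level, or forcing it may cause reductive loss of the C7 bromine. The fallback removes sulfur oxidatively and sets out from 9.
- N-Chlorosuccinimide in CH2Cl2 at rt should give 7-bromo-3-chloro-3-(methylthio)indolin-2-one F2.
- Hydrolysis with HgO and BF3·OEt2 in aqueous THF (HgO acting as thiol scavenger) should give 7-bromoisatin F3.
- Hydrazine hydrate in refluxing EtOH should give 7-bromoisatin 3-hydrazone F4.
- NaOEt in refluxing EtOH (Wolff–Kishner reduction, to which the aryl bromide is inert) should expel dinitrogen and return 7-bromooxindole 10.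

Step 4. The electron-rich 2-bromoindole may be hydrolysed back to the lactam or oligomerise under the acidic phosphorus halide conditions and on work-up. The fallback installs the C2 bromine by directed metalation on an N-protected indole and sets out from 10.
- Reduction with i-Bu2AlH in toluene/THF (0 °C to rt, acidic work-up to dehydrate the hemiaminal) should give 7-bromoindole F5.
- Boc2O with catalytic DMAP in MeCN should give tert-butyl 7-bromoindole-1-carboxylate F6.
- LiN(i-Pr)2 in THF at −78 °C should remove the C2 proton under carbamate direction, without bromine–lithium exchange, to give tert-butyl 7-bromo-2-lithioindole-1-carboxylate F7.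
- A BrCCl2CCl2Br quench should give tert-butyl 2,7-dibromoindole-1-carboxylate F8.
- K2CO3 in MeOH at rt should remove the carbamate under non-acidic conditions and return 2,7-dibromoindole 12.

**Further compounds**

F1 | step 1 | chloro(2-ethoxy-2-oxoethyl)methylsulfonium chloride | CCOC(=O)C[S+](C)Cl.[Cl-]
F2 | step 3 | 7-bromo-3-chloro-3-(methylthio)indolin-2-one (racemic) | CSC1(Cl)C(=O)Nc2c(Br)cccc21
F3 | step 3 | 7-bromoisatin (7-bromoindoline-2,3-dione) | O=C1Nc2c(Br)cccc2C1=O
F4 | step 3 | (Z)-7-bromo-3-hydrazonoindolin-2-one | N/N=C1\C(=O)Nc2c(Br)cccc21
F5 | step 4 | 7-bromo-1H-indole | Brc1cccc2cc[nH]c12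
F6 | step 4 | tert-butyl 7-bromoindole-1-carboxylate | CC(C)(C)OC(=O)n1ccc2cccc(Br)c21
F7 | step 4 | tert-butyl 7-bromo-2-lithioindole-1-carboxylate | [Li]c1cc2cccc(Br)c2n1C(=O)OC(C)(C)C
F8 | step 4 | tert-butyl 2,7-dibromoindole-1-carboxylate | CC(C)(C)OC(=O)n1c(Br)cc2cccc(Br)c21
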